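The data stem from a simulated flask for substances that don't exist; noise was put on by code.

The vessel is closed and stirred, so Z that forms stays in it until it passes on to X, and the flasks eta, zeta and epsilon share a charge and differ in their temperature history.

| flask | E | Q | temperature | remark | time |
|---|---|---|---|---|---|
| larch | 0.053 M | 4 equiv | −14 °C | run made earlier |  |
| ash | 0.12 M | 4 equiv | 0 °C | run made earlier |  |
| eta | 0.079 M | 4.00 equiv |  | at 5 °C until 20 h, from then on at −20 °C | 3.0 d |
| zeta | 0.079 M | 4.00 equiv | −20 °C |  | 3.0 d |
| epsilon | 0.079 M | 4.00 equiv | 5 °C |  | 3.0 d |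

| run | time / h | Z / % |
|---|---|---|
| larch | 3.00 | 86.4 |
| larch | 6.00 | 85.4 |
| larch | 10.0 | 76.8 |
| larch | 15.0 | 68.8 |
| larch | 25.0 | 50.8 |
| larch | 40.0 | 37.5 |
| ash | 3.00 | 59.0 |
| ash | 6.00 | 35.2 |
| ash | 8.00 | 23.7 |
| ash | 12.0 | 12.9 |
| ash | 15.0 | 8.5 |

(standard deviation of a reading: 1 percentage point)

* the best flask by amount of Z, in percent of the E charged; "all alike" if 1.5 percentage points covers them all (eta / zeta / epsilon / all alike)
* amount of Z at the end, in percent of the E charged, eta
* amount of Z at the end, in percent of the E charged, zeta
* amount of Z at the end, in percent of the E charged, epsilon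

- the analysis behind the earlier runs scatters by 1 percentage point, standard deviation
- steps thought possible: E + Q -> Z; Z -> X

Each E takes one Q and the charge holds 4.00 equiv, so E is the limiting reagent. The larch flask already shows Z at 86.4% after 3.00 h, a time short against the 3.0 d asked, so I set formation aside and keep two times, the hold and the half-life of Z. The falling readings give me a first-order decay of c_Z of 0.0242 h⁻¹ in larch and 0.161 h⁻¹ in ash, and together these readings give an activation energy of 79.8 kJ mol⁻¹. Extrapolated, my half-life of Z is 68.9 h at −20 °C and 2.28 h at 5 °C. I work with the fraction left, which is two to the power minus the hold number, the hold time divided by the half-life of Z at the flask's temperature: for zeta that number is 1.05, so I expect 48.4% of Z there. For epsilon it is 31.5, which leaves nothing I could read against a scatter of 1 percentage point. Hold numbers add along a flask, so eta collects 9.51, and I expect 0.137% there.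

The forecast names zeta, with 0.3% for eta, 49% for zeta and 0% for epsilon: “Zeta is clearly best, though the extrapolation gives it a wide range.” My figures for zeta and eta lie below its own.

The flasks give zeta as best, with 0.0752% in eta, 45.9% in zeta and 0% in epsilon.

    E + Q → Z, rate k1*[E]^1.5*[Q] (k = 22.3 M⁻¹·⁵ h⁻¹, Ea = 54.0 kJ mol⁻¹)
    Z → X (k = 0.0110 h⁻¹, Ea = 80.0 kJ mol⁻¹)
    (constants at −20 °C)

The equations put a fractional order in E into formation, yet zeta reaches half conversion by 0.452 h, short against its 3.0 d, so I leave the hold number 1.05 of zeta counted from the start of that flask. Taken out of epsilon, the passage of Z into X lifts the end value of Z from 0% to >99.9%, and the half-life of Z by that passage in epsilon, 0.086 d, is short against the hold, a hold number of 34.9. In eta my summed hold number of 9.51 gave me 0.137%, and the flask holds a lower Z of 0.0752%.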